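- Take the closed, stirred vessel, charged with solid substrate and partner, and compare two amounts: the target plateau in molar terms and the partner charged.

| setting | noon | autumn | flask |
|---|---|---|---|
| solid substrate | 0.095 M | 0.14 M | 0.095 M |
| partner | 0.0998 M | 0.0998 M | 0.0998 M |
| temperature | 80 °C | 65 °C | 80 °C |
| remark | the very flask that is asked about, followed so far | run made earlier |  |
| time |  |  | 40 min |

| run | time / min | target / % | solid substrate / % |
|---|---|---|---|
| noon | 6.00 | 16.0 | 0 |
| noon | 12.0 | 15.4 | 0 |
| noon | 20.0 | 15.5 | 1.8 |
| noon | 25.0 | 15.3 | 0 |
| noon | 30.0 | 15.2 | 0.3 |
| autumn | 2.00 | 7.0 | 8.4 |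
| autumn | 5.00 | 11.9 | 2.4 |
| autumn | 6.00 | 12.3 | 1.1 |
| autumn | 10.0 | 13.7 | 0 |
| autumn | 12.0 | 13.0 | 0.1 |

(each reading ± 0.5 percentage points)

- the volume of additions can be left aside
- the earlier runs were read with a standard deviation of 0.5 percentage points
- at the start none of the solid substrate is in solution
- a reading or a percentage of target counts all its forms, free or not

- east: at 40 min raise the temperature by 20 K, then wait 40 min
- south-west: change nothing and wait 40 min more
- north-east: at 40 min add partner, 100 % of the amount charged, then wait 40 min

- target, in percent of the solid substrate first charged, at 40 min
- what to do for the largest gain in target; "none" if nothing gains more than 2 percentage points (east / south-west / north-east / none)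
- target present, in percent of the solid substrate first charged, after south-west
- target present, in percent of the solid substrate first charged, after north-east

- Average the noon readings: target stands flat at 15.5 % of the substrate charge.
- Reckon from that noon plateau 14.7 % as the partner yield Y, target formed per partner charged. The autumn run reads 18.7 %, higher than noon, at the cooler setting.
- Note the autumn reading at 2.00 min: solid and target together hold 15.4 %, so 84.6 % of the autumn charge has left the solid without being read as target.
- Bet, as my own reckoning, that partner is the limiting reagent and that substrate remains in an unread form. Partner is unread, so test this with a dose: a fresh charge should return the same Y, giving 31.0 % after north-east. Expect 15.5 % now and after waiting, and choose north-east.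
- The forecast differs: 15.2 % now, 15 % after south-west, 14.9 % after north-east, best none, holding that “the reaction has stopped for lack of substrate, not partner”.
- The flask gives 15.9 % now, 15.9 % after south-west and 30.2 % after north-east. The best option is north-east, gaining 14 percentage points, against 0 points for east.

    solid substrate ⇌ dissolved substrate, rate k1*(cs1 - [dissolved substrate]) while solid is left; crystals form when [dissolved substrate] > cs1 (solubility = 37.0 mM, k = 0.471 /s)
    2 solid substrate → self-condensation product (k = 0.677 /M/s, Ea = 72.0 kJ/mol)
    dissolved substrate + partner → target (k = 0.211 /M/s, Ea = 71.0 kJ/mol)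
    solid product ⇌ target, rate k4*(cs4 - [target]) while solid is left; crystals form when [target] > cs4 (solubility = 2.90 mM, k = 0.751 /s)
    partner → decomposed reagent (k = 0.0328 /s, Ea = 95.0 kJ/mol)
    partner ⇌ dormant form (K = 0.890, k = 0.0825 /s, Ea = 95.0 kJ/mol, ΔH = −28.0 kJ/mol)
    partner → side product (k = 0.00704 /s, Ea = 86.0 kJ/mol)
    (constants at 80 °C)

- Read this flask at 40.0 min: partner stands at 0 % and dissolved substrate at 38.9 %. With the depletion of partner taken away, the run reaches 63.3 % against 15.9 %, the main reason for the plateau. The second dose returned Y = 13.7 %, against 14.7 % read from the noon readings. The neighbour flask at 95 °C, with partner at 0 %, shows Y = 9.96 %, lower than the 14.7 % read at noon.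

The runs are simulated for an exercise, noise included.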